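**Retrosynthetic overview**
1. Target 25 is opened at the side-chain C=C (cross metathesis), at the enol-ester C(sp2)–O bond (Cu coupling of an (E)-alkenyl iodide) and at the CH2OH group (Morita–Baylis–Hillman).
2. The cycloheptenone comes from a cyclohexenone by one-carbon ring enlargement. A LiCHBr2 adduct gives a β-oxido carbenoid, and a 1,2-alkenyl shift inserts the carbon between C=O and C=C.
3. The acetonyl-bearing centre comes from anti alkylation of the α'-enolate with a base-stable masked acetonyl chloride.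
4. The quaternary and tertiary centres come from a desymmetrising Rh/diene 1,4-alkenylation of prochiral 4-allyl-4-methylcyclohexadienone.
5. Ring order: the only carbocycle is taken as a six-membered ring from p-cresol (step 1) and is enlarged to seven members in step 5.

Assumption: the (R,R)-bod*-type diene is taken to deliver the alkenyl group with the same facial sense it shows on cyclohex-2-enone. If the sense is opposite, the (S,S)-ligand is used.

**Step 1**
Reactants: 1 4-methylphenol (p-cresol); 2 allyltrimethylsilane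
Product: 3 4-allyl-4-methylcyclohexa-2,5-dien-1-one
Conditions: PhI(OAc)2 (1.1 equiv), 2 (4 equiv), HFIP/CH2Cl2, 0 °C, 10 min
Reagents that add atoms: none
Why: Oxidative dearomatisation (oxidative Hosomi–Sakurai allylation), in which the iodane turns the phenol into a phenoxenium-type electrophile that the allylsilane traps at the methyl-bearing para carbon; the product is achiral, so no stereocentre is set yet.

**Step 2**
Reactants: 3 4-allyl-4-methylcyclohexa-2,5-dien-1-one; 4 ethynyltrimethylsilane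
Product: 6 (4S,5R)-4-allyl-4-methyl-5-[(E)-2-(trimethylsilyl)vinyl]cyclohex-2-en-1-one, via alkenylboronate 5 (not isolated)
Conditions: 4, HBpin, Cp2Zr(H)Cl (5 mol %), Et3N (10 mol %), neat, 60 °C; then 3, 5 (1.2 equiv), [RhCl(C2H4)2]2 (2.5 mol %), (R,R)-2,5-bis(3,5-di-tert-butylphenyl)bicyclo[2.2.2]octa-2,5-diene (5.5 mol %), KOH (0.3 equiv), dioxane/H2O 10:1, 30 °C
Reagents that add atoms: none
Why: Proposed new method: desymmetrising Rh(I)/chiral-diene 1,4-alkenylation of an all-carbon 4,4-dialkylcyclohexadienone. The alkenyl-Rh species binds one enone π-face as dictated by the diene (this fixes 5R). Of the two enantiotopic C=C bonds, the one whose bound face carries CH3 rather than CH2CH=CH2 inserts faster, because the syn γ-substituent sits under the bulky aryl wing of the ligand (this fixes 4S, alkenyl cis to CH3). The minor (4R,5R) adduct keeps an enone whose catalyst-preferred face is the open CH3 face, so it is drained by a second addition, which upgrades the dr. The closest known reaction types are the Hayashi–Miyaura asymmetric 1,4-addition to cyclohexenones and Cu-catalysed desymmetrisation of 4,4-disubstituted cyclohexadienones with alkylmetals.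

**Step 3**
Reactants: 6 (4S,5R)-4-allyl-4-methyl-5-[(E)-2-(trimethylsilyl)vinyl]cyclohex-2-en-1-one; 7 2-(chloromethyl)-3,5-dioxahex-1-ene
Product: 9 (4S,5R,6S)-4-allyl-6-[2-(methoxymethoxy)allyl]-4-methyl-5-[(E)-2-(trimethylsilyl)vinyl]cyclohex-2-en-1-one, via lithium enolate 8 (not isolated)
Conditions: LDA (1.05 equiv), THF, −78 °C; 7 (1.5 equiv), Bu4NI (0.2 equiv), DMPU, −78 to −20 °C; neutral work-up, Et3N-deactivated SiO2
Reagents that add atoms: none
Why: Kinetic α'-enolate alkylation, clean because C4 is quaternary and no γ-deprotonation can compete; the allylic electrophile enters anti to the neighbouring C5 alkenyl group and gives the 5,6-trans product (6S), which is also the thermodynamic epimer, while the enol ether masks the acetonyl ketone against the organolithium steps.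

**Step 4**
Reactants: 9 (4S,5R,6S)-4-allyl-6-[2-(methoxymethoxy)allyl]-4-methyl-5-[(E)-2-(trimethylsilyl)vinyl]cyclohex-2-en-1-one; 10 dibromomethane
Product: 13 (4S,5R,6S)-4-allyl-1-(dibromomethyl)-6-[2-(methoxymethoxy)allyl]-4-methyl-5-[(E)-2-(trimethylsilyl)vinyl]cyclohex-2-en-1-ol (C1 epimers), via dibromomethyllithium 11 (not isolated), via lithium alkoxide 12 (not isolated)
Conditions: 10 (3 equiv), LDA (2.5 equiv, added last to 9 + 10), THF, −90 °C; AcOH quench at −90 °C
Reagents that add atoms: none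
Why: 1,2-Addition of the hard carbanion LiCHBr2, generated in the presence of the ketone, to the enone carbonyl; the new carbinol centre becomes sp2 again in step 5, so its configuration does not matter.

**Step 5**
Reactants: 13 (4S,5R,6S)-4-allyl-1-(dibromomethyl)-6-[2-(methoxymethoxy)allyl]-4-methyl-5-[(E)-2-(trimethylsilyl)vinyl]cyclohex-2-en-1-ol
Product: 17 (5S,6R,7S)-5-allyl-5-methyl-7-(2-oxopropyl)-6-[(E)-2-(trimethylsilyl)vinyl]cyclohept-2-en-1-one, via oxido carbenoid 14 (not isolated), via lithium dienolate 15 (not isolated), via deconjugated enol ether 16 (not isolated)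
Conditions: n-BuLi (2.2 equiv), THF, −95 to 0 °C; then 1 M HCl, THF, rt
Reagents that add atoms: water, SMILES O
Why: Nozaki–Yamamoto β-oxido carbenoid ring enlargement (a semipinacol-type 1,2-shift), in which Br/Li exchange gives the carbenoid and the alkoxide push drives migration of the sp2 carbon C2 (alkenyl far better than alkyl) with loss of LiBr; the enolate forms only on the inserted carbon, so the three stereocentres are untouched, and the HCl work-up unmasks the methyl ketone and moves the C=C into conjugation.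

**Step 6**
Reactants: 17 (5S,6R,7S)-5-allyl-5-methyl-7-(2-oxopropyl)-6-[(E)-2-(trimethylsilyl)vinyl]cyclohept-2-en-1-one; 18 formaldehyde
Product: 19 (5S,6R,7S)-5-allyl-2-(hydroxymethyl)-5-methyl-7-(2-oxopropyl)-6-[(E)-2-(trimethylsilyl)vinyl]cyclohept-2-en-1-one
Conditions: 18 (37 % aq, 5 equiv), DMAP (0.5 equiv), THF, 40 °C
Reagents that add atoms: none
Why: Morita–Baylis–Hillman hydroxymethylation, in which DMAP adds reversibly to C3, the enolate takes up formaldehyde at C2 and loss of DMAP restores the now trisubstituted enone; any residual cyclohept-3-enone isomer is funnelled through 17 under the mildly basic conditions, and no stereocentre is created.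

**Step 7**
Reactants: 19 (5S,6R,7S)-5-allyl-2-(hydroxymethyl)-5-methyl-7-(2-oxopropyl)-6-[(E)-2-(trimethylsilyl)vinyl]cyclohept-2-en-1-one
Product: 20 (5S,6R,7S)-5-allyl-2-(hydroxymethyl)-6-[(E)-2-iodovinyl]-5-methyl-7-(2-oxopropyl)cyclohept-2-en-1-one
Conditions: NIS (1.1 equiv), MeCN, 0 °C, dark
Reagents that add atoms: N-iodosuccinimide, SMILES O=C1CCC(=O)N1I
Why: Electrophilic ipso-iododesilylation, in which the β-silicon effect makes the vinylsilane the most nucleophilic alkene present and the (E) geometry is retained.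

**Step 8**
Reactants: 20 (5S,6R,7S)-5-allyl-2-(hydroxymethyl)-6-[(E)-2-iodovinyl]-5-methyl-7-(2-oxopropyl)cyclohept-2-en-1-one; 21 3-methylbut-2-enoic acid
Product: 23 (E)-2-[(5S,6S,7S)-5-allyl-2-(hydroxymethyl)-5-methyl-1-oxo-7-(2-oxopropyl)cyclohept-2-en-6-yl]vinyl 3-methylbut-2-enoate, via caesium carboxylate 22 (not isolated)
Conditions: 21 (2 equiv), Cs2CO3 (equimolar with 21, so that no free carbonate remains), CuI (20 mol %), 3,4,7,8-tetramethyl-1,10-phenanthroline (40 mol %), toluene/THF, 60 °C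
Reagents that add atoms: none
Why: Ullmann-type Cu(I)-catalysed C(sp2)–O coupling of an alkenyl iodide with a carboxylate, which is stereoretentive and fixes the (E)-enol ester; only the weakly basic carboxylate and hydrogen carbonate are present, so the 1,4-diketone, the enone and the free CH2OH survive.

**Step 9**
Reactants: 23 (E)-2-[(5S,6S,7S)-5-allyl-2-(hydroxymethyl)-5-methyl-1-oxo-7-(2-oxopropyl)cyclohept-2-en-6-yl]vinyl 3-methylbut-2-enoate; 24 2-methylbut-3-en-2-ol
Product: 25 (5S,6S,7S)-2-(hydroxymethyl)-5-[(E)-4-hydroxy-4-methylpent-2-en-1-yl]-5-methyl-6-[(E)-2-(3-methylbut-2-enoyloxy)vinyl]-7-(2-oxopropyl)cyclohept-2-en-1-one (CNP0351090.2)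
Conditions: 24 (10 equiv), Hoveyda–Grubbs II (5 mol %), CH2Cl2, 40 °C
Reagents that add atoms: none
Why: Olefin cross metathesis of the only terminal alkene with a hindered tertiary allylic alcohol gives the (E)-alkene; the enone, senecioate and enol-ester alkenes are too substituted or too deactivated to take part, and no stereocentre is touched.

**Compound list**
1 | 4-methylphenol | Cc1ccc(O)cc1 | starting material
2 | allyltrimethylsilane | C=CC[Si](C)(C)C | starting material
3 | 4-allyl-4-methylcyclohexa-2,5-dien-1-one | CC1(CC=C)C=CC(=O)C=C1 | intermediate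
4 | ethynyltrimethylsilane | C#C[Si](C)(C)C | starting material
5 | (E)-4,4,5,5-tetramethyl-2-[2-(trimethylsilyl)vinyl]-1,3,2-dioxaborolane | C[Si](C)(C)/C=C/B1OC(C)(C)C(C)(C)O1 | intermediate
6 | (4S,5R)-4-allyl-4-methyl-5-[(E)-2-(trimethylsilyl)vinyl]cyclohex-2-en-1-one | C1C(=O)C=C[C@](C)(CC=C)[C@H]1/C=C/[Si](C)(C)C | intermediate
7 | 2-(chloromethyl)-3,5-dioxahex-1-ene | COCOC(=C)CCl | starting material
8 | lithium cross-conjugated dienolate of 6 | C1=C(O[Li])C=C[C@](C)(CC=C)[C@H]1/C=C/[Si](C)(C)C | intermediate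
9 | (4S,5R,6S)-4-allyl-6-[2-(methoxymethoxy)allyl]-4-methyl-5-[(E)-2-(trimethylsilyl)vinyl]cyclohex-2-en-1-one | COCOC(=C)C[C@@H]1C(=O)C=C[C@](C)(CC=C)[C@H]1/C=C/[Si](C)(C)C | intermediate
10 | dibromomethane | BrCBr | starting material
11 | dibromomethyllithium | [Li]C(Br)Br | intermediate
12 | lithium alkoxide of 13 | COCOC(=C)C[C@@H]1C(O[Li])(C(Br)Br)C=C[C@](C)(CC=C)[C@H]1/C=C/[Si](C)(C)C | intermediate
13 | (4S,5R,6S)-4-allyl-1-(dibromomethyl)-6-[2-(methoxymethoxy)allyl]-4-methyl-5-[(E)-2-(trimethylsilyl)vinyl]cyclohex-2-en-1-ol (C1 epimers) | COCOC(=C)C[C@@H]1C(O)(C(Br)Br)C=C[C@](C)(CC=C)[C@H]1/C=C/[Si](C)(C)C | intermediate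
14 | β-oxido carbenoid (O-lithio, C-lithio-bromo) | COCOC(=C)C[C@@H]1C(O[Li])(C([Li])Br)C=C[C@](C)(CC=C)[C@H]1/C=C/[Si](C)(C)C | intermediate
15 | ring-enlarged lithium cyclohepta-1,3-dienolate | COCOC(=C)C[C@@H]1C(O[Li])=CC=C[C@](C)(CC=C)[C@H]1/C=C/[Si](C)(C)C | intermediate
16 | (5S,6R,7S)-5-allyl-7-[2-(methoxymethoxy)allyl]-5-methyl-6-[(E)-2-(trimethylsilyl)vinyl]cyclohept-3-en-1-one | COCOC(=C)C[C@@H]1C(=O)CC=C[C@](C)(CC=C)[C@H]1/C=C/[Si](C)(C)C | intermediate
17 | (5S,6R,7S)-5-allyl-5-methyl-7-(2-oxopropyl)-6-[(E)-2-(trimethylsilyl)vinyl]cyclohept-2-en-1-one | CC(=O)C[C@@H]1C(=O)C=CC[C@](C)(CC=C)[C@H]1/C=C/[Si](C)(C)C | intermediate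
18 | formaldehyde | C=O | starting material
19 | (5S,6R,7S)-5-allyl-2-(hydroxymethyl)-5-methyl-7-(2-oxopropyl)-6-[(E)-2-(trimethylsilyl)vinyl]cyclohept-2-en-1-one | CC(=O)C[C@@H]1C(=O)C(CO)=CC[C@](C)(CC=C)[C@H]1/C=C/[Si](C)(C)C | intermediate
20 | (5S,6R,7S)-5-allyl-2-(hydroxymethyl)-6-[(E)-2-iodovinyl]-5-methyl-7-(2-oxopropyl)cyclohept-2-en-1-one | CC(=O)C[C@@H]1C(=O)C(CO)=CC[C@](C)(CC=C)[C@H]1/C=C/I | intermediate
21 | 3-methylbut-2-enoic acid | CC(C)=CC(=O)O | starting material
22 | caesium 3-methylbut-2-enoate | [Cs+].CC(C)=CC(=O)[O-] | intermediate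
23 | (E)-2-[(5S,6S,7S)-5-allyl-2-(hydroxymethyl)-5-methyl-1-oxo-7-(2-oxopropyl)cyclohept-2-en-6-yl]vinyl 3-methylbut-2-enoate | CC(=O)C[C@@H]1C(=O)C(CO)=CC[C@](C)(CC=C)[C@H]1/C=C/OC(=O)C=C(C)C | intermediate
24 | 2-methylbut-3-en-2-ol | CC(C)(O)C=C | starting material
25 | CNP0351090.2 | CC(=O)C[C@@H]1C(=O)C(CO)=CC[C@](C)(C/C=C/C(C)(C)O)[C@H]1/C=C/OC(=O)C=C(C)C | target

Total step count: 9. Longest linear sequence: 9.

**Steps most likely to fail**

*Step 2 (proposed new step).*
- The ee should be high, because the π-face is under catalyst control. The discrimination between CH3 and CH2CH=CH2 on that face may be only moderate. I expect about 5:1, upgraded by sacrificial over-addition of the minor isomer.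
- The dienone may also compete with the chiral diene for rhodium.
- The fallback uses known chemistry, sets out from 3 and returns at 6.
- An ene-reductase (old-yellow-enzyme type, NADPH recycled with glucose/GDH) reduces one enantiotopic C=C of 3 to (R)-4-allyl-4-methylcyclohex-2-en-1-one F1.
- A catalyst-controlled Hayashi–Miyaura addition of 5 (Rh/(R)-BINAP, aq dioxane) to the single remaining enone gives (3R,4R)-4-allyl-4-methyl-3-[(E)-2-(trimethylsilyl)vinyl]cyclohexan-1-one F2.
- Kinetic deprotonation away from the branched carbon (LDA, TMSCl) gives the trimethylsilyl enol ether F3. Saegusa–Ito oxidation with Pd(OAc)2 then re-installs the enone of 6.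

*Step 5.*
- Migration of the sec-alkyl carbon C6 could compete with the alkenyl shift. Collapse of the bromo alkoxide to a bromo epoxide is a second possible side reaction.
- The fallback fixes the regiochemistry by construction through a radical cyclopropanol-type enlargement. It sets out from 9 and returns at 17.
- PPTS in aqueous acetone unmasks 9 to (4S,5R,6S)-4-allyl-4-methyl-6-(2-oxopropyl)-5-[(E)-2-(trimethylsilyl)vinyl]cyclohex-2-en-1-one F4.
- Rh-catalysed 1,4-hydrosilylation (Et3SiH, RhCl(PPh3)3) gives the regiodefined triethylsilyl enol ether F5.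
- Furukawa cyclopropanation (Et2Zn, CH2I2) gives the 1-(triethylsilyloxy)bicyclo[4.1.0]heptane F6.
- FeCl3 in DMF cleaves the internal bond to the 3-chlorocycloheptanone F7. NaOAc in MeOH then eliminates to 17.

*Step 8.*
- Carboxylates are poor partners in Cu(I) vinylation. The product is also an acyl donor towards the free CH2OH.
- The fallback reverses the polarity to an oxidative coupling. It sets out from 20 and returns at 23.
- Miyaura borylation (B2pin2, PdCl2(PPh3)2, KOPh, toluene, 50 °C) gives the (E)-alkenyl pinacol boronate F8.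
- KHF2 in aqueous MeOH gives the potassium (E)-alkenyltrifluoroborate F9.
- A Chan–Lam-type acyloxylation with 21 (CuBr, DMAP, 4 Å MS, O2, CH2Cl2, 40 °C) gives 23 with retention of geometry.

**Further compounds**
F1 | step 2 | (R)-4-allyl-4-methylcyclohex-2-en-1-one | O=C1C=C[C@@](C)(CC=C)CC1
F2 | step 2 | (3R,4R)-4-allyl-4-methyl-3-[(E)-2-(trimethylsilyl)vinyl]cyclohexan-1-one | C1C(=O)CC[C@](C)(CC=C)[C@H]1/C=C/[Si](C)(C)C
F3 | step 2 | trimethylsilyl enol ether of F2 (C1=C6) | C1C(O[Si](C)(C)C)=CC[C@](C)(CC=C)[C@H]1/C=C/[Si](C)(C)C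
F4 | step 5 | (4S,5R,6S)-4-allyl-4-methyl-6-(2-oxopropyl)-5-[(E)-2-(trimethylsilyl)vinyl]cyclohex-2-en-1-one | CC(=O)C[C@@H]1C(=O)C=C[C@](C)(CC=C)[C@H]1/C=C/[Si](C)(C)C
F5 | step 5 | triethylsilyl enol ether from 1,4-hydrosilylation of F4 | CC(=O)C[C@@H]1C(O[Si](CC)(CC)CC)=CC[C@](C)(CC=C)[C@H]1/C=C/[Si](C)(C)C
F6 | step 5 | 1-(triethylsilyloxy)bicyclo[4.1.0]heptane from F5 | CC(=O)C[C@@H]1C2(O[Si](CC)(CC)CC)CC2C[C@](C)(CC=C)[C@H]1/C=C/[Si](C)(C)C
F7 | step 5 | 3-chlorocycloheptanone from F6 | CC(=O)C[C@@H]1C(=O)CC(Cl)C[C@](C)(CC=C)[C@H]1/C=C/[Si](C)(C)C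
F8 | step 8 | (E)-alkenyl pinacol boronate from 20 | CC(=O)C[C@@H]1C(=O)C(CO)=CC[C@](C)(CC=C)[C@H]1/C=C/B2OC(C)(C)C(C)(C)O2
F9 | step 8 | potassium (E)-alkenyltrifluoroborate from F8 | CC(=O)C[C@@H]1C(=O)C(CO)=CC[C@](C)(CC=C)[C@H]1/C=C/[B-](F)(F)F.[K+]
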